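**Plan**
1. Retrosynthesis: the C3–OH / C2=CH2 array is undone by a retro-ene to the ring enol ether O1–C2(CH3)=C3. The cyclohexane bond C1'–C2' is cut next (key step). C3'–Br / C4'–Cl then go back to a (Z)-allylic alcohol, O1–C6 / C5–Br to a prenyl alkene plus a C2 carbinol, and C3=C1' to a ketophosphonate plus an aldehyde.
2. Forward: a prenylated ketophosphonate and an aldehyde cut from neryl acetate are joined by a Horner–Wadsworth–Emmons reaction. The oxane ring is closed first (bromoetherification), the side chain is bromochlorinated, the cyclohexane is closed last, and a singlet-oxygen ene reaction ends the route.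
3. Enabling feature: the C3' bromine of the target is equatorial, hence anti-periplanar to the ring bond C1'–C2', and C1' sits on C3 beside the O1–C2 unit. C2' can therefore react as the CH2 end of a bromine-bridged cation, the exocyclic C3=C1' alkene of the finished oxane is the nucleophile, and the C3 cation is discharged by the C2 hydrogen onto O1-stabilised C2.
4. Stereochemistry: C2 is set by catalysis (CBS), relays to C5 in the bromoetherification and is then erased. C5 relays to C3 in the ene reaction. C3' and C4' are set by catalytic enantioselective bromochlorination, and C3' relays to C1' in the key step.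

Key step: step 10

Atom labels (kept for the same atoms in all precursors): oxane O1, C2 (=CH2), C3 (OH), C4, C5 (Br), C6 (two CH3); cyclohexane C1' (on C3), C2', C3' (Br), C4' (CH3, Cl), C5', C6'.
Assumption: the enantiomer of the Schiff-base ligand in step 8 is the one that delivers the (2S,3S)-bromochloride.

**Route**

Step 1
Reactants: 1 diethyl (2-oxopropyl)phosphonate; 2 prenyl bromide (1-bromo-3-methylbut-2-ene)
Product: 3 diethyl (6-methyl-2-oxohept-5-en-3-yl)phosphonate (racemic)
Conditions: NaH, THF, 0 °C → rt
Reagents that add atoms: none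
Why: C-alkylation of the sodium salt of the β-ketophosphonate at the carbon between P and C=O (SN2 on the primary allylic bromide) brings in C4, C5, C6 and both C6 methyls, and the new stereocentre is lost in step 4.

Step 2
Reactants: 4 neryl acetate ((2Z)-3,7-dimethylocta-2,6-dien-1-yl acetate)
Product: 5 (2Z)-5-(3,3-dimethyloxiran-2-yl)-3-methylpent-2-en-1-yl acetate (racemic at the oxirane carbon)
Conditions: mCPBA, CH2Cl2, 0 °C
Reagents that add atoms: meta-chloroperoxybenzoic acid, O=C(OO)c1cccc(Cl)c1
Why: Prilezhaev epoxidation should take only the distal trisubstituted alkene, the 2,3-alkene being deactivated by the allylic acetate, and the oxirane stereocentre is removed in step 3.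

Step 3
Reactants: 5 (2Z)-5-(3,3-dimethyloxiran-2-yl)-3-methylpent-2-en-1-yl acetate
Product: 6 (2Z)-3-methyl-6-oxohex-2-en-1-yl acetate
Conditions: H5IO6, THF/Et2O, 0 °C
Reagents that add atoms: none
Why: periodic acid opens the epoxide to the diol and cleaves it (glycol cleavage) to the aldehyde carbon C1' and acetone, leaving the (Z)-alkene and the acetate untouched.

Step 4
Reactants: 3 diethyl (6-methyl-2-oxohept-5-en-3-yl)phosphonate; 6 (2Z)-3-methyl-6-oxohex-2-en-1-yl acetate
Product: 7 (2Z,6E)-7-acetyl-3,10-dimethylundeca-2,6,9-trien-1-yl acetate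
Conditions: NaH, THF, 0 °C → rt
Reagents that add atoms: none
Why: Horner–Wadsworth–Emmons olefination of the α-branched ketophosphonate should give the trisubstituted enone mainly as the E isomer (acetyl trans to the chain), which is carried on after chromatography, although the geometry of C3=C1' has no bearing on the final stereocentres.

Step 5
Reactants: 7 (2Z,6E)-7-acetyl-3,10-dimethylundeca-2,6,9-trien-1-yl acetate
Product: 8 (2Z,6E)-7-[(1R)-1-hydroxyethyl]-3,10-dimethylundeca-2,6,9-trien-1-yl acetate
Conditions: (S)-2-methyl-CBS-oxazaborolidine (cat.), catecholborane, toluene, −78 °C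
Reagents that add atoms: none
Why: CBS reduction, 1,2-selective on the enone, should set C2 as R because the branched alkenyl group acts as the large and the methyl as the small substituent of the ketone bound to the (S)-oxazaborolidine.

Step 6
Reactants: 8 (2Z,6E)-7-[(1R)-1-hydroxyethyl]-3,10-dimethylundeca-2,6,9-trien-1-yl acetate
Product: 9 (2Z,6E)-6-[(2R,5R)-5-bromo-2,6,6-trimethyloxan-3-ylidene]-3-methylhex-2-en-1-yl acetate
Conditions: TBCO, CH2Cl2, −78 → 0 °C
Reagents that add atoms: 2,4,4,6-tetrabromocyclohexa-2,5-dienone, O=C1C(Br)=CC(Br)(Br)C=C1Br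
Why: 6-endo bromoetherification (Markovnikov opening at tertiary C6, by the C2 hydroxyl, of the bromonium ion of the most electron-rich prenyl alkene) through a chair in which the C2 methyl is equatorial (an axial one would clash with the axial C6 methyl) and anti addition leaves bromine equatorial, which should give the 2,5-trans ring and so set C5 as R.

Step 7
Reactants: 9 (2Z,6E)-6-[(2R,5R)-5-bromo-2,6,6-trimethyloxan-3-ylidene]-3-methylhex-2-en-1-yl acetate
Product: 10 (2Z,6E)-6-[(2R,5R)-5-bromo-2,6,6-trimethyloxan-3-ylidene]-3-methylhex-2-en-1-ol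
Conditions: K2CO3, MeOH, 0 °C
Reagents that add atoms: none
Why: base-catalysed transesterification removes the primary acetate, and the secondary equatorial ring bromide is not expected to react under these mild conditions.

Step 8
Reactants: 10 (2Z,6E)-6-[(2R,5R)-5-bromo-2,6,6-trimethyloxan-3-ylidene]-3-methylhex-2-en-1-ol
Product: 11 (2S,3S,6E)-2-bromo-6-[(2R,5R)-5-bromo-2,6,6-trimethyloxan-3-ylidene]-3-chloro-3-methylhexan-1-ol
Conditions: NBS, ClTi(OiPr)3, chiral tridentate Schiff-base (salicylaldimine amino alcohol) ligand (cat.), hexanes, −20 °C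
Reagents that add atoms: N-bromosuccinimide, O=C1CCC(=O)N1Br; chlorotitanium triisopropoxide, CC(C)O[Ti](Cl)(OC(C)C)OC(C)C
Why: titanium/Schiff-base-catalysed enantioselective bromochlorination of an allylic alcohol, in which only the alkene of the titanium-bound allylic alkoxide reacts, bromine goes to C3' and chloride adds anti at tertiary C4', and the ligand decides the face, so that the (Z)-alkene should give the (3'S,4'S) bromochloride.

Step 9
Reactants: 11 (2S,3S,6E)-2-bromo-6-[(2R,5R)-5-bromo-2,6,6-trimethyloxan-3-ylidene]-3-chloro-3-methylhexan-1-ol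
Product: 12 (2S,3S,6E)-2-bromo-6-[(2R,5R)-5-bromo-2,6,6-trimethyloxan-3-ylidene]-3-chloro-3-methylhexyl trifluoromethanesulfonate
Conditions: Tf2O, 2,6-di-tert-butyl-4-methylpyridine, CH2Cl2, −78 °C
Reagents that add atoms: trifluoromethanesulfonic anhydride, O=S(=O)(OS(=O)(=O)C(F)(F)F)C(F)(F)F
Why: O-sulfonylation of the primary alcohol with a hindered, non-nucleophilic base, the triflate being kept cold and used at once.

Step 10
Reactants: 12 (2S,3S,6E)-2-bromo-6-[(2R,5R)-5-bromo-2,6,6-trimethyloxan-3-ylidene]-3-chloro-3-methylhexyl trifluoromethanesulfonate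
Product: 15 (3R)-3-bromo-5-[(1S,3S,4S)-3-bromo-4-chloro-4-methylcyclohexyl]-2,2,6-trimethyl-3,4-dihydro-2H-pyran, via bromonium triflate 13 (not isolated), via oxocarbenium triflate 14 (not isolated)
Conditions: (CF3)2CHOH (HFIP), 2,6-di-tert-butyl-4-methylpyridine, 0 °C → rt; then Et3N
Reagents that add atoms: none
Why: Proposed new method: in HFIP the primary triflate at C2' should ionise with anchimeric assistance of the vicinal C3' bromine to the bromonium ion 13, whose CH2 end is attacked by the exocyclic C3=C1' alkene, and the tertiary C3 cation is discharged at once by a 1,2-shift of the axial C2 hydrogen to give the O1-stabilised oxocarbenium ion 14, which the pyridine base deprotonates at C3 to the ring enol ether (an exocyclic isomer would equilibrate to it in the buffered medium). The closest known reaction types are the solvolytic cation–olefin cyclisation of primary sulfonates and the bromonium-ion cation–olefin cyclisations set off in HFIP by ionising a leaving group next to a bromine; new here are the C–C bond formation at the CH2 end of a terminal bromonium ion and the hydride-shift ending. The cyclohexane closes through a chair in the 6-endo mode with respect to the bromonium ion (6-exo-tet with respect to the triflate carbon). The only new stereocentre, C1', is controlled by C3': backside opening of the bromonium ion holds the C3'–Br bond anti to the forming C1'–C2' bond, that is equatorial, which places the C4' chlorine equatorial and the C4' methyl axial, and the alkene then reacts with its oxane end equatorial, giving the 1',3'-cis, (1'S) ring. The step needs attack at C2' and not at C3', which the neopentyl-like hindrance and the electron-withdrawing C4' chlorine at C3' and the six- over five-membered ring should secure; it needs ionisation of the triflate before the tertiary chloride, secured by the leaving-group ability; and it needs the hydride shift from C2 to win over proton loss from C1' or C4, secured by the gain of the oxocarbenium ion and by the axial C2–H bond lying parallel to the empty orbital at C3.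

Step 11
Reactants: 15 (3R)-3-bromo-5-[(1S,3S,4S)-3-bromo-4-chloro-4-methylcyclohexyl]-2,2,6-trimethyl-3,4-dihydro-2H-pyran
Product: 17 (3S,5R)-5-bromo-3-[(1S,3S,4S)-3-bromo-4-chloro-4-methylcyclohexyl]-6,6-dimethyl-2-methylideneoxan-3-ol, via tertiary allylic hydroperoxide 16 (not isolated)
Conditions: O2, hν (visible), tetraphenylporphyrin (cat.), CH2Cl2, −78 °C; then PPh3, −78 °C → rt
Reagents that add atoms: dioxygen, O=O
Why: Schenck ene reaction of singlet oxygen with the enol ether, in which oxygen bonds to the nucleophilic β-carbon C3 and takes a hydrogen from the C2 methyl (the only allylic hydrogen on the oxygen-bearing carbon) so that the double bond moves to C2=CH2, the attack being expected axially on the face anti to the axial C6 methyl and opposite to the equatorial C5 bromine (3S), after which PPh3 reduces the hydroperoxide to the alcohol.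

**Compound list**
1 | diethyl (2-oxopropyl)phosphonate | CCOP(=O)(CC(C)=O)OCC | starting material
2 | prenyl bromide (1-bromo-3-methylbut-2-ene) | CC(C)=CCBr | starting material
3 | diethyl (6-methyl-2-oxohept-5-en-3-yl)phosphonate (racemic) | CCOP(=O)(OCC)C(CC=C(C)C)C(C)=O | intermediate
4 | neryl acetate, (2Z)-3,7-dimethylocta-2,6-dien-1-yl acetate | CC(C)=CCC/C(C)=C\COC(C)=O | starting material
5 | (2Z)-5-(3,3-dimethyloxiran-2-yl)-3-methylpent-2-en-1-yl acetate (racemic at the oxirane carbon) | CC1(C)OC1CC/C(C)=C\COC(C)=O | intermediate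
6 | (2Z)-3-methyl-6-oxohex-2-en-1-yl acetate | O=CCC/C(C)=C\COC(C)=O | intermediate
7 | (2Z,6E)-7-acetyl-3,10-dimethylundeca-2,6,9-trien-1-yl acetate | CC(=O)/C(CC=C(C)C)=C/CC/C(C)=C\COC(C)=O | intermediate
8 | (2Z,6E)-7-[(1R)-1-hydroxyethyl]-3,10-dimethylundeca-2,6,9-trien-1-yl acetate | C[C@@H](O)/C(CC=C(C)C)=C/CC/C(C)=C\COC(C)=O | intermediate
9 | (2Z,6E)-6-[(2R,5R)-5-bromo-2,6,6-trimethyloxan-3-ylidene]-3-methylhex-2-en-1-yl acetate | C[C@H]1OC(C)(C)[C@H](Br)C/C1=C\CC/C(C)=C\COC(C)=O | intermediate
10 | (2Z,6E)-6-[(2R,5R)-5-bromo-2,6,6-trimethyloxan-3-ylidene]-3-methylhex-2-en-1-ol | C[C@H]1OC(C)(C)[C@H](Br)C/C1=C\CC/C(C)=C\CO | intermediate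
11 | (2S,3S,6E)-2-bromo-6-[(2R,5R)-5-bromo-2,6,6-trimethyloxan-3-ylidene]-3-chloro-3-methylhexan-1-ol | C[C@H]1OC(C)(C)[C@H](Br)C/C1=C\CC[C@](C)(Cl)[C@@H](Br)CO | intermediate
12 | (2S,3S,6E)-2-bromo-6-[(2R,5R)-5-bromo-2,6,6-trimethyloxan-3-ylidene]-3-chloro-3-methylhexyl trifluoromethanesulfonate | C[C@H]1OC(C)(C)[C@H](Br)C/C1=C\CC[C@](C)(Cl)[C@@H](Br)COS(=O)(=O)C(F)(F)F | intermediate
13 | bromonium (bromiranium) trifluoromethanesulfonate from 12: the C3' bromine bridges C2' and C3', configurations at C2, C5, C3', C4' as in 12 | C[C@H]1OC(C)(C)[C@H](Br)C/C1=C\CC[C@](C)(Cl)[C@@H]2C[Br+]2.[O-]S(=O)(=O)C(F)(F)F | intermediate (not isolated)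
14 | (3S,5R)-5-bromo-3-[(1S,3S,4S)-3-bromo-4-chloro-4-methylcyclohexyl]-2,6,6-trimethyl-3,4,5,6-tetrahydropyrylium trifluoromethanesulfonate (cyclic oxocarbenium ion, C3–H taken from C2) | CC1=[O+]C(C)(C)[C@H](Br)C[C@H]1[C@H]1CC[C@](C)(Cl)[C@@H](Br)C1.[O-]S(=O)(=O)C(F)(F)F | intermediate (not isolated)
15 | (3R)-3-bromo-5-[(1S,3S,4S)-3-bromo-4-chloro-4-methylcyclohexyl]-2,2,6-trimethyl-3,4-dihydro-2H-pyran | CC1=C([C@H]2CC[C@](C)(Cl)[C@@H](Br)C2)C[C@@H](Br)C(C)(C)O1 | intermediate
16 | (3S,5R)-5-bromo-3-[(1S,3S,4S)-3-bromo-4-chloro-4-methylcyclohexyl]-3-hydroperoxy-6,6-dimethyl-2-methylideneoxane | C=C1OC(C)(C)[C@H](Br)C[C@]1(OO)[C@H]1CC[C@](C)(Cl)[C@@H](Br)C1 | intermediate (not isolated)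
17 | (3S,5R)-5-bromo-3-[(1S,3S,4S)-3-bromo-4-chloro-4-methylcyclohexyl]-6,6-dimethyl-2-methylideneoxan-3-ol | C=C1OC(C)(C)[C@H](Br)C[C@]1(O)[C@H]1CC[C@](C)(Cl)[C@@H](Br)C1 | target

**Step count**
Total: 11 steps. Longest linear sequence: 10 steps (4 → 17, steps 2 to 11).

**Steps most likely to fail**

1. Step 10 (Proposed new method).
   - What may go wrong: opening of the bromonium ion at its secondary carbon (five-membered ring, bromine moving to the CH2 group); capture of the ion by the solvent; acid-induced migration of the exocyclic C3=C1' double bond into the oxane ring before ring closure; or loss of a proton from C1' or C4 in place of the hydride shift.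
   - Fallback (known chemistry, setting out from 9 and coming back at 15): the (Z)-allylic acetate of 9 is ionised with TMSOTf (CH2Cl2, −78 °C) to the neryl-type allyl cation, which the C3=C1' alkene captures in the classical terpinyl-type cation–olefin cyclisation. The same hydride shift and a MeOH/Et3N quench should give the methyl ketal (5R)-5-bromo-2-methoxy-2,6,6-trimethyl-3-(4-methylcyclohex-3-en-1-yl)oxane F1. Bromochlorination of its ring alkene with NBS and Et4NCl (CH2Cl2, −78 → 0 °C) should give the trans-bromochloride ketal (5R)-5-bromo-3-[(1S,3S,4S)-3-bromo-4-chloro-4-methylcyclohexyl]-2-methoxy-2,6,6-trimethyloxane F2. TMSOTf/iPr2NEt, followed by a trace of PPTS to bring the double bond into the ring, eliminates methanol to 15. This path gives up the relay: C1', C3' and C4' would arise without control, so the (1'S,3'S,4'S) isomer would have to be separated from its diastereomers, and it is expected to be a minor component.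

2. Step 11.
   - What may go wrong: [2+2] addition of singlet oxygen across C2=C3 (dioxetane, then cleavage of the oxane ring) in competition with the ene path, and incomplete discrimination between the two faces at C3.
   - Fallback (setting out from 15 and coming back at 17): epoxidation with dimethyldioxirane (acetone/CH2Cl2, −78 °C) should give the 2,3-epoxide (4R)-4-bromo-6-[(1S,3S,4S)-3-bromo-4-chloro-4-methylcyclohexyl]-1,3,3-trimethyl-2,7-dioxabicyclo[4.1.0]heptane F3, with the oxirane oxygen trans to the ring bromine. TMSOTf/2,6-lutidine (CH2Cl2, −78 °C) opens the alkoxy epoxide to the oxocarbenium ion and removes a proton from the C2 methyl (epoxide to allylic silyl ether isomerisation; C3 has no hydrogen, so only the exocyclic enol ether can form), giving trimethyl({(3S,5R)-5-bromo-3-[(1S,3S,4S)-3-bromo-4-chloro-4-methylcyclohexyl]-6,6-dimethyl-2-methylideneoxan-3-yl}oxy)silane F4. TBAF (THF, 0 °C) then gives 17. This answers the dioxetane problem; the facial preference is the same as in step 11.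

3. Step 6.
   - What may go wrong: ring closure in the five-membered (5-exo) mode, and attack of the bromine source on the other two alkenes.
   - Fallback (setting out from 8 and coming back at 9): the five-membered mode is accepted. NBS in CH2Cl2 should give the 2,5-trans-oxolane with the tertiary bromide, (2Z,6E)-6-[(2R,5S)-5-(2-bromopropan-2-yl)-2-methyloxolan-3-ylidene]-3-methylhex-2-en-1-yl acetate F5. ZnBr2 (CH2Cl2) then ionises the tertiary bromide with help of the ring oxygen to the bicyclic oxonium ion, which bromide reopens at the secondary carbon with inversion (β-halo ether ring expansion) to give 9.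

**Further compounds**
F1 | step 10 | (5R)-5-bromo-2-methoxy-2,6,6-trimethyl-3-(4-methylcyclohex-3-en-1-yl)oxane (isomer mixture at C2, C3, C1') | COC1(C)OC(C)(C)[C@H](Br)CC1C1CCC(C)=CC1
F2 | step 10 | (5R)-5-bromo-3-[(1S,3S,4S)-3-bromo-4-chloro-4-methylcyclohexyl]-2-methoxy-2,6,6-trimethyloxane (wanted cyclohexane isomer, mixture at C2 and C3) | COC1(C)OC(C)(C)[C@H](Br)CC1[C@H]1CC[C@](C)(Cl)[C@@H](Br)C1
F3 | step 11 | (4R)-4-bromo-6-[(1S,3S,4S)-3-bromo-4-chloro-4-methylcyclohexyl]-1,3,3-trimethyl-2,7-dioxabicyclo[4.1.0]heptane (oxirane oxygen trans to the ring bromine) | C[C@@]12O[C@@]1(C[C@@H](Br)C(C)(C)O2)[C@H]1CC[C@](C)(Cl)[C@@H](Br)C1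
F4 | step 11 | trimethyl({(3S,5R)-5-bromo-3-[(1S,3S,4S)-3-bromo-4-chloro-4-methylcyclohexyl]-6,6-dimethyl-2-methylideneoxan-3-yl}oxy)silane | C=C1OC(C)(C)[C@H](Br)C[C@]1(O[Si](C)(C)C)[C@H]1CC[C@](C)(Cl)[C@@H](Br)C1
F5 | step 6 | (2Z,6E)-6-[(2R,5S)-5-(2-bromopropan-2-yl)-2-methyloxolan-3-ylidene]-3-methylhex-2-en-1-yl acetate | C[C@H]1O[C@H](C(C)(C)Br)C/C1=C\CC/C(C)=C\COC(C)=O
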